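**Retrosynthetic overview**
1. The terminal (Z)-enyne is taken back to a propargyl side chain (Cadiot–Chodkiewicz coupling, cis-semireduction, desilylation) on the dibromo-2,8-dioxabicyclo[5.2.1]decane core.
2. The tetrahydrofuran ring (formed last) comes from transannular bromoetherification of an α,α′-trans oxocene with a side-chain hydroxyl; this sets the bridgehead C–O and the second C–Br together.
3. The oxocene (formed first) comes from RCM of an acyclic diene ether; its C–Br comes from an alcohol by Appel inversion, and both carbinol centres from chelation-controlled additions to α-alkoxy aldehydes.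
4. Key C–C disconnection: the allyl–C bond at the ether carbon α to the ester. It is made from a glycolate α-cation (enolonium-type a2 synthon: ethyl glyoxylate locked as a cis-1,3-dioxolan-4-one on (R)-2-hydroxybutanoic acid) and an allylsilane, with inversion, which fixes the trans relationship across the ether oxygen.
5. Ring order: dioxolanone template (opened in the key step) → oxocene (RCM) → tetrahydrofuran (bromoetherification).

Assumption: the SMILES is taken literally, i.e. (1S,3R,4S,6S,7S,9S)-4,6-dibromo-3-ethyl-9-[(2Z)-pent-2-en-4-yn-1-yl]-2,8-dioxabicyclo[5.2.1]decane, in which the hydrogens on C1 and C3 are trans across O2.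

**Step 1**
Reactants: 1 (2R)-2-hydroxybutanoic acid; 2 ethyl glyoxylate
Product: 4 ethyl (2R,5R)-5-ethyl-4-oxo-1,3-dioxolane-2-carboxylate (2,5-cis), via bis-silyl derivative 3 (not isolated)
Conditions: TMSCl, Et3N, CH2Cl2, 0 °C → rt, filter, concentrate; then 2 (freshly distilled), TMSOTf (5 mol %), CH2Cl2, −78 °C
Reagents that add atoms: none
Why: Silyl-mediated (Noyori-type) acetalisation of the α-hydroxy acid with the very electrophilic glyoxylate aldehyde closes the 1,3-dioxolan-4-one; the 2,5-cis isomer is favoured (minor trans isomer removed by chromatography) and C5 keeps the (R) configuration of 1.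

**Step 2**
Reactants: 4 ethyl (2R,5R)-5-ethyl-4-oxo-1,3-dioxolane-2-carboxylate; 5 allyltrimethylsilane
Product: 6 (2R)-2-{[(2S)-1-ethoxy-1-oxopent-4-en-2-yl]oxy}butanoic acid
Conditions: 5 (2 equiv), TiCl4 (1.1 equiv), CH2Cl2, −78 → −40 °C; aq. HCl work-up
Reagents that add atoms: none
Why: Proposed new method: TiCl4 activates the lactone carbonyl so that the C2–O(acyl) bond of the acetal breaks while the allylsilane attacks C2 anti to the departing titanium carboxylate (SN2-like Hosomi–Sakurai substitution, inversion), so the carbon α to the ester, which is the nucleophile in an ordinary glycolate-enolate allylation, reacts here as a glycolate α-cation (enolonium-type a2 synthon) with the nucleophilic allyl terminus and the cis acetal is translated into the (2S) ether centre; the closest known reaction is the TiCl4-mediated opening of 2-alkyl- and 2-aryl-1,3-dioxolan-4-ones and 1,3-dioxan-4-ones by allylsilanes and silyl enol ethers, which goes with inversion at the acetal carbon, the new element being the electron-poor 2-alkoxycarbonyl acetal.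

**Step 3**
Reactants: 6 (2R)-2-{[(2S)-1-ethoxy-1-oxopent-4-en-2-yl]oxy}butanoic acid
Product: 8 ethyl (2S)-2-{[(2R)-1-oxobutan-2-yl]oxy}pent-4-enoate, via acid chloride 7 (not isolated)
Conditions: (COCl)2, DMF (cat.), CH2Cl2, 0 °C → rt, evaporate; then LiAlH(OtBu)3 (1.05 equiv), THF, −78 °C; crude aldehyde used at once
Reagents that add atoms: none
Why: Acid chloride formation followed by low-temperature reduction with the hindered hydride LiAlH(OtBu)3 stops at the aldehyde and leaves the ethyl ester alone; no stereocentre is touched.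

**Step 4**
Reactants: 8 ethyl (2S)-2-{[(2R)-1-oxobutan-2-yl]oxy}pent-4-enoate; 9 allyltributylstannane
Product: 10 ethyl (2S)-2-{[(3R,4R)-4-hydroxyhept-6-en-3-yl]oxy}pent-4-enoate
Conditions: 9 (1.5 equiv), MgBr2·OEt2 (3 equiv), CH2Cl2, −78 → −20 °C; quench cold; use promptly
Reagents that add atoms: none
Why: Chelation-controlled (Cram-chelate, Keck-type) allylation: MgBr2 bridges the aldehyde oxygen and the α-ether oxygen and the allylstannane adds from the face away from the ethyl group, giving the syn (4R) alcohol.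

**Step 5**
Reactants: 10 ethyl (2S)-2-{[(3R,4R)-4-hydroxyhept-6-en-3-yl]oxy}pent-4-enoate
Product: 11 ethyl (2S,4Z,7R,8R)-8-ethyl-7-hydroxy-3,6,7,8-tetrahydro-2H-oxocine-2-carboxylate
Conditions: Grubbs II (5 mol %), CH2Cl2 (2 mM), 40 °C
Reagents that add atoms: none
Why: Ring-closing metathesis; the gauche O–C–C–O arrangement of the vicinal ether and hydroxyl groups preorganises the diene, and the eight-membered ring can only hold the Z alkene.

**Step 6**
Reactants: 11 ethyl (2S,4Z,7R,8R)-8-ethyl-7-hydroxy-3,6,7,8-tetrahydro-2H-oxocine-2-carboxylate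
Product: 12 ethyl (2S,4Z,7S,8R)-7-bromo-8-ethyl-3,6,7,8-tetrahydro-2H-oxocine-2-carboxylate
Conditions: CBr4, (n-Oct)3P, toluene, 70 °C
Reagents that add atoms: carbon tetrabromide BrC(Br)(Br)Br
Why: Appel bromination; SN2 displacement of the alkoxyphosphonium by bromide inverts C7, (7R)-OH to (7S)-Br, while the ester keeps the other oxygen function masked.

**Step 7**
Reactants: 12 ethyl (2S,4Z,7S,8R)-7-bromo-8-ethyl-3,6,7,8-tetrahydro-2H-oxocine-2-carboxylate
Product: 13 (2S,4Z,7S,8R)-7-bromo-8-ethyl-3,6,7,8-tetrahydro-2H-oxocine-2-carbaldehyde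
Conditions: DIBAL-H (1.1 equiv), CH2Cl2, −78 °C; Rochelle salt; crude aldehyde used at once
Reagents that add atoms: none
Why: DIBAL-H half-reduction of the α-alkoxy ester stops at the aldehyde through the stable aluminium hemiacetal at −78 °C; the secondary bromide and all stereocentres are untouched.

**Step 8**
Reactants: 13 (2S,4Z,7S,8R)-7-bromo-8-ethyl-3,6,7,8-tetrahydro-2H-oxocine-2-carbaldehyde; 14 allenyltributylstannane
Product: 15 (1S)-1-[(2S,4Z,7S,8R)-7-bromo-8-ethyl-3,6,7,8-tetrahydro-2H-oxocin-2-yl]but-3-yn-1-ol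
Conditions: 14 (1.5 equiv), MgBr2·OEt2 (3 equiv), CH2Cl2, −78 → −20 °C
Reagents that add atoms: none
Why: Chelation-controlled SE2′ propargylation: MgBr2 chelates the aldehyde and the ring oxygen, and the allenylstannane attacks the face away from the ring CH2, giving the syn (1S) homopropargylic alcohol.

**Step 9**
Reactants: 15 (1S)-1-[(2S,4Z,7S,8R)-7-bromo-8-ethyl-3,6,7,8-tetrahydro-2H-oxocin-2-yl]but-3-yn-1-ol
Product: 16 (1S,3R,4S,6S,7S,9S)-4,6-dibromo-3-ethyl-9-(prop-2-yn-1-yl)-2,8-dioxabicyclo[5.2.1]decane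
Conditions: NBS (1.1 equiv), MeCN, 0 °C → rt, dark
Reagents that add atoms: N-bromosuccinimide O=C1CCC(=O)N1Br
Why: Transannular bromoetherification: the bromonium forms on the alkene face opposite the side-chain hydroxyl, which attacks C4 of the oxocene 5-exo, and the anti addition sets the bridgehead C–O (7S) and the C–Br (6S) in one step.

**Step 10**
Reactants: 16 (1S,3R,4S,6S,7S,9S)-4,6-dibromo-3-ethyl-9-(prop-2-yn-1-yl)-2,8-dioxabicyclo[5.2.1]decane; 17 (bromoethynyl)tri(propan-2-yl)silane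
Product: 18 {5-[(1S,3R,4S,6S,7S,9S)-4,6-dibromo-3-ethyl-2,8-dioxabicyclo[5.2.1]decan-9-yl]penta-1,3-diyn-1-yl}tri(propan-2-yl)silane
Conditions: 17, CuCl (10 mol %), NH2OH·HCl, n-BuNH2 (30 % aq.), CH2Cl2, 0 °C
Reagents that add atoms: none
Why: Cadiot–Chodkiewicz coupling of the terminal alkyne with the bromoalkyne under Cu(I) and amine; no stereocentre is involved and the secondary bromides are inert at 0 °C.

**Step 11**
Reactants: 18 {5-[(1S,3R,4S,6S,7S,9S)-4,6-dibromo-3-ethyl-2,8-dioxabicyclo[5.2.1]decan-9-yl]penta-1,3-diyn-1-yl}tri(propan-2-yl)silane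
Product: 20 {(3Z)-5-[(1S,3R,4S,6S,7S,9S)-4,6-dibromo-3-ethyl-2,8-dioxabicyclo[5.2.1]decan-9-yl]pent-3-en-1-yn-1-yl}tri(propan-2-yl)silane, via C3-boryl enyne 19 (not isolated)
Conditions: Sia2BH (from BH3·THF and 2-methylbut-2-ene, 1.1 equiv), THF, 0 °C; then AcOH, 50 °C
Reagents that add atoms: none
Why: Zweifel-type monohydroboration of the silyl-capped 1,3-diyne at the unhindered triple bond (syn addition) and protonolysis of the alkenylborane with retention give the Z-enyne; the TIPS-alkyne is shielded.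

**Step 12**
Reactants: 20 {(3Z)-5-[(1S,3R,4S,6S,7S,9S)-4,6-dibromo-3-ethyl-2,8-dioxabicyclo[5.2.1]decan-9-yl]pent-3-en-1-yn-1-yl}tri(propan-2-yl)silane
Product: 21 (1S,3R,4S,6S,7S,9S)-4,6-dibromo-3-ethyl-9-[(2Z)-pent-2-en-4-yn-1-yl]-2,8-dioxabicyclo[5.2.1]decane
Conditions: TBAF, AcOH (1:1), THF, 0 °C → rt
Reagents that add atoms: none
Why: Fluoride-mediated protodesilylation of the alkynylsilane, buffered with acetic acid so that the secondary bromides are not eliminated, releases the terminal (Z)-enyne of the target.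

**Compound list**
1 | (2R)-2-hydroxybutanoic acid | CC[C@@H](O)C(=O)O | starting material
2 | ethyl glyoxylate | CCOC(=O)C=O | starting material
3 | trimethylsilyl (2R)-2-[(trimethylsilyl)oxy]butanoate | CC[C@@H](O[Si](C)(C)C)C(=O)O[Si](C)(C)C | intermediate
4 | ethyl (2R,5R)-5-ethyl-4-oxo-1,3-dioxolane-2-carboxylate | CC[C@H]1O[C@@H](C(=O)OCC)OC1=O | intermediate
5 | allyltrimethylsilane | C=CC[Si](C)(C)C | starting material
6 | (2R)-2-{[(2S)-1-ethoxy-1-oxopent-4-en-2-yl]oxy}butanoic acid | CC[C@@H](O[C@@H](CC=C)C(=O)OCC)C(=O)O | intermediate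
7 | ethyl (2S)-2-{[(2R)-1-chloro-1-oxobutan-2-yl]oxy}pent-4-enoate | CC[C@@H](O[C@@H](CC=C)C(=O)OCC)C(Cl)=O | intermediate
8 | ethyl (2S)-2-{[(2R)-1-oxobutan-2-yl]oxy}pent-4-enoate | CC[C@@H](O[C@@H](CC=C)C(=O)OCC)C=O | intermediate
9 | allyltributylstannane | C=CC[Sn](CCCC)(CCCC)CCCC | starting material
10 | ethyl (2S)-2-{[(3R,4R)-4-hydroxyhept-6-en-3-yl]oxy}pent-4-enoate | CC[C@@H](O[C@@H](CC=C)C(=O)OCC)[C@H](O)CC=C | intermediate
11 | ethyl (2S,4Z,7R,8R)-8-ethyl-7-hydroxy-3,6,7,8-tetrahydro-2H-oxocine-2-carboxylate | CCOC(=O)[C@@H]1C/C=C\C[C@@H](O)[C@@H](CC)O1 | intermediate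
12 | ethyl (2S,4Z,7S,8R)-7-bromo-8-ethyl-3,6,7,8-tetrahydro-2H-oxocine-2-carboxylate | CCOC(=O)[C@@H]1C/C=C\C[C@H](Br)[C@@H](CC)O1 | intermediate
13 | (2S,4Z,7S,8R)-7-bromo-8-ethyl-3,6,7,8-tetrahydro-2H-oxocine-2-carbaldehyde | O=C[C@@H]1C/C=C\C[C@H](Br)[C@@H](CC)O1 | intermediate
14 | allenyltributylstannane | C=C=C[Sn](CCCC)(CCCC)CCCC | starting material
15 | (1S)-1-[(2S,4Z,7S,8R)-7-bromo-8-ethyl-3,6,7,8-tetrahydro-2H-oxocin-2-yl]but-3-yn-1-ol | C#CC[C@H](O)[C@@H]1C/C=C\C[C@H](Br)[C@@H](CC)O1 | intermediate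
16 | (1S,3R,4S,6S,7S,9S)-4,6-dibromo-3-ethyl-9-(prop-2-yn-1-yl)-2,8-dioxabicyclo[5.2.1]decane | C#CC[C@@H]1O[C@H]2C[C@@H]1O[C@H](CC)[C@@H](Br)C[C@@H]2Br | intermediate
17 | (bromoethynyl)tri(propan-2-yl)silane | BrC#C[Si](C(C)C)(C(C)C)C(C)C | starting material
18 | {5-[(1S,3R,4S,6S,7S,9S)-4,6-dibromo-3-ethyl-2,8-dioxabicyclo[5.2.1]decan-9-yl]penta-1,3-diyn-1-yl}tri(propan-2-yl)silane | CC(C)[Si](C#CC#CC[C@@H]1O[C@H]2C[C@@H]1O[C@H](CC)[C@@H](Br)C[C@@H]2Br)(C(C)C)C(C)C | intermediate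
19 | {(3Z)-5-[(1S,3R,4S,6S,7S,9S)-4,6-dibromo-3-ethyl-2,8-dioxabicyclo[5.2.1]decan-9-yl]-1-[tri(propan-2-yl)silyl]pent-3-en-1-yn-3-yl}bis(3-methylbutan-2-yl)borane | CC(C)[Si](C#C/C(B(C(C)C(C)C)C(C)C(C)C)=C\C[C@@H]1O[C@H]2C[C@@H]1O[C@H](CC)[C@@H](Br)C[C@@H]2Br)(C(C)C)C(C)C | intermediate
20 | {(3Z)-5-[(1S,3R,4S,6S,7S,9S)-4,6-dibromo-3-ethyl-2,8-dioxabicyclo[5.2.1]decan-9-yl]pent-3-en-1-yn-1-yl}tri(propan-2-yl)silane | CC(C)[Si](C#C/C=C\C[C@@H]1O[C@H]2C[C@@H]1O[C@H](CC)[C@@H](Br)C[C@@H]2Br)(C(C)C)C(C)C | intermediate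
21 | (1S,3R,4S,6S,7S,9S)-4,6-dibromo-3-ethyl-9-[(2Z)-pent-2-en-4-yn-1-yl]-2,8-dioxabicyclo[5.2.1]decane | C#C/C=C\C[C@@H]1O[C@H]2C[C@@H]1O[C@H](CC)[C@@H](Br)C[C@@H]2Br | target

**Total steps:** 12. **Longest linear sequence:** 12 steps (1 → 21).

**Steps most likely to fail**

Step 2 (opening of the ester-substituted acetal). The likely failure is loss of stereospecificity through a loose ion pair, so that 10 later arrives mixed with its C2 epimer. The fallback sets out from 10 and returns at 13, and replaces kinetic control by thermodynamic control on a six-membered lactone. The contaminant is ethyl (2R)-2-{[(3R,4R)-4-hydroxyhept-6-en-3-yl]oxy}pent-4-enoate F1. Heating the mixture with PPTS in toluene at 80 °C lactonises 10 to the all-equatorial (3S,5R,6R)-5-ethyl-3,6-di(prop-2-en-1-yl)-1,4-dioxan-2-one F2 and F1 to its C3 epimer, (3R,5R,6R)-5-ethyl-3,6-di(prop-2-en-1-yl)-1,4-dioxan-2-one F3. Catalytic DBU epimerises F3 at the carbon α to the lactone carbonyl into F2, because only F2 has all three substituents equatorial. Me(MeO)NH·HCl with AlMe3 opens F2 to (2S)-2-{[(3R,4R)-4-hydroxyhept-6-en-3-yl]oxy}-N-methoxy-N-methylpent-4-enamide F4. Grubbs II closes this to (2S,4Z,7R,8R)-8-ethyl-7-hydroxy-N-methoxy-N-methyl-3,6,7,8-tetrahydro-2H-oxocine-2-carboxamide F5. CBr4 and (n-Oct)3P give (2S,4Z,7S,8R)-7-bromo-8-ethyl-N-methoxy-N-methyl-3,6,7,8-tetrahydro-2H-oxocine-2-carboxamide F6, and DIBAL-H at −78 °C reduces F6 to 13. The same detour also rescues the case in which 10 lactonises before the metathesis.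

Step 9 (transannular bromoetherification in the unprecedented α,α′-trans series). The likely failure is 6-endo closure or intermolecular bromination.

Step 11 (chemoselective cis-semireduction of the diyne). The likely failure is over-reduction or attack at the wrong triple bond. The fallback sets out from 16 (so it also bypasses step 10) and returns at 20, building the Z alkene before the second alkyne is attached. NIS with catalytic AgNO3 in acetone gives (1S,3R,4S,6S,7S,9S)-4,6-dibromo-3-ethyl-9-(3-iodoprop-2-yn-1-yl)-2,8-dioxabicyclo[5.2.1]decane F7. Diimide (2-nitrobenzenesulfonylhydrazide, Et3N, THF/i-PrOH) reduces it to (1S,3R,4S,6S,7S,9S)-4,6-dibromo-3-ethyl-9-[(2Z)-3-iodoprop-2-en-1-yl]-2,8-dioxabicyclo[5.2.1]decane F8. Sonogashira coupling with (triisopropylsilyl)acetylene (Pd(PPh3)4, CuI, i-Pr2NH) gives 20 with retention of the Z geometry.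

**Further compounds**
F1 | step 2 | ethyl (2R)-2-{[(3R,4R)-4-hydroxyhept-6-en-3-yl]oxy}pent-4-enoate | CC[C@@H](O[C@H](CC=C)C(=O)OCC)[C@H](O)CC=C
F2 | step 2 | (3S,5R,6R)-5-ethyl-3,6-di(prop-2-en-1-yl)-1,4-dioxan-2-one | C=CC[C@@H]1O[C@H](CC)[C@@H](CC=C)OC1=O
F3 | step 2 | (3R,5R,6R)-5-ethyl-3,6-di(prop-2-en-1-yl)-1,4-dioxan-2-one | C=CC[C@H]1O[C@H](CC)[C@@H](CC=C)OC1=O
F4 | step 2 | (2S)-2-{[(3R,4R)-4-hydroxyhept-6-en-3-yl]oxy}-N-methoxy-N-methylpent-4-enamide | CC[C@@H](O[C@@H](CC=C)C(=O)N(C)OC)[C@H](O)CC=C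
F5 | step 2 | (2S,4Z,7R,8R)-8-ethyl-7-hydroxy-N-methoxy-N-methyl-3,6,7,8-tetrahydro-2H-oxocine-2-carboxamide | CON(C)C(=O)[C@@H]1C/C=C\C[C@@H](O)[C@@H](CC)O1
F6 | step 2 | (2S,4Z,7S,8R)-7-bromo-8-ethyl-N-methoxy-N-methyl-3,6,7,8-tetrahydro-2H-oxocine-2-carboxamide | CON(C)C(=O)[C@@H]1C/C=C\C[C@H](Br)[C@@H](CC)O1
F7 | step 11 | (1S,3R,4S,6S,7S,9S)-4,6-dibromo-3-ethyl-9-(3-iodoprop-2-yn-1-yl)-2,8-dioxabicyclo[5.2.1]decane | IC#CC[C@@H]1O[C@H]2C[C@@H]1O[C@H](CC)[C@@H](Br)C[C@@H]2Br
F8 | step 11 | (1S,3R,4S,6S,7S,9S)-4,6-dibromo-3-ethyl-9-[(2Z)-3-iodoprop-2-en-1-yl]-2,8-dioxabicyclo[5.2.1]decane | I/C=C\C[C@@H]1O[C@H]2C[C@@H]1O[C@H](CC)[C@@H](Br)C[C@@H]2Br
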